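## The problem

Cathafuran C (22) is an achiral 2-arylbenzofuran. A 6-hydroxybenzofuran is joined through C2 to a crowded ring B: C1' carries the benzofuran, C2' the vinylic carbon of a 2,2-dimethylpyran, C3' the pyran oxygen, C4' a hydrogen, C5' a free hydroxyl and C6' a prenyl group. No stereocentre has to be set, so the task is one of regiochemistry. The two meta oxygens of ring B must end up different, and both carbon substituents must sit on the positions flanking the biaryl bond, not at C4', where a 5-arylresorcinol reacts most readily. The C2–C1' bond has two ortho substituents on ring B, which speaks against forming it late by cross-coupling and against late electrophilic substitution next to it. Several groups are fragile: the prenyl double bond beside a free phenol (acid closes a chroman; halogens, peracids, quinone oxidants and hydrogenation attack it), the enol-ether-like double bond of the 2H-chromene, the electron-rich C3 of the benzofuran, and the phenols. The feature that opens the structure is that ring B, read as C3'(O)–C4'(H)–C5'(O) with the aryl-bearing C1' opposite C4', is the aromatised form of a 5-arylcyclohexane-1,3-dione whose aryl carbon is flanked by an ester-bearing carbon (C2') and a prenyl-bearing carbon (C6'). Such a dione is the product of a Michael–Claisen union of an α-prenyl enone (C1', C6', C5', C4') with a malonate (C2', C3' and the future pyran carbon), so every substituent of ring B is placed by construction. The stereocentres of the dione are transient and matter only in that the later dehydrogenation needs one hydrogen syn to a leaving group.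

## Retrosynthesis

Target 22 is traced first to its bis(methoxymethyl) ether 21; no skeletal bond is cut. Both phenols must be masked during the ring B synthesis and the redox adjustments. An acetal is the common phenol protecting group that tolerates an aryllithium, hot alkoxide, an amide base and a hydride and still leaves without hydrogenation or a strong Lewis acid. The forward step must cleave two aryl acetals with acid weak enough to spare the prenyl group beside the freed hydroxyl and the chromene double bond.

In 21 the pyran ring is opened at O1–C2 and C3–C4 (chromene numbering), giving salicylaldehyde 17 and alkenylboronic acid 18. The usual chromene syntheses start at the phenol oxygen and let the reagent choose an ortho carbon; on ring B that choice would lie between C2' and the more reactive C4'. With this cut the carbon is already in place at C2' as a formyl group and only the hydroxyl next to it can close the ring, so no positional isomer can form. The precursor has four carbons and one ring fewer. The forward reaction must form an iminium ion at an aldehyde with two ortho substituents, transfer the alkenyl group from boron, and lose the amine to a quinone methide that electrocyclises.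

Aldehyde 17 is traced through benzylic alcohol 16 and ester 15 to resorcylate 14; only C–O and C–H bonds at the one-carbon substituent change, and one acetal is added. Direct reduction of 14 is avoided: a 2,4-dihydroxybenzoate is deactivated towards hydride as its bis-phenoxide, and its benzylic alcohol loses water to quinone methides that are reduced further. The two hydroxyls of 14 differ sharply, one being tied to the ester carbonyl by a hydrogen bond, so the free one can be protected alone; here the two oxygens of ring B become permanently different. Forward, a hindered ester must be reduced without hydrogenolysis and the alcohol oxidised without touching a phenol.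

Resorcylate 14 is the dehydro form of dione ester 11; no skeletal bond is cut, one C=C bond (C1'–C2') is removed. Bromine, iodine, mercury salts and quinones, the usual reagents for aromatising cyclohexane-1,3-diones, all attack a prenyl group, and a quinone oxidant would close the wrong chromene from the C5' hydroxyl. The unsaturation is therefore introduced by selenoxide elimination. The ester makes C2'–H the second most acidic position of 11, so the dianion can be functionalised there and nowhere else. The forward step needs site-selective selenenylation and a hydrogen on C1' syn to selenium.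

Dione ester 11 is cut at C1'–C2' and C3'–C4', giving enone 8 and dimethyl malonate 9. The neighbouring [3+3] cuts are poorer: cutting C1'–C6' instead of C1'–C2' asks a simple ester or ketone enolate to act as Michael donor, and a ketone donor would have to react through its more substituted α-carbon or the prenyl group would end up at C4'. In the chosen pairing the prenyl group is locked on the α-carbon of the acceptor, the donor is the most forgiving carbon acid available, and the ring can close only from the methyl group. The precursor is acyclic and has no stereocentre. The forward reaction must achieve conjugate addition to a trisubstituted, heteroaryl-conjugated enone and be pulled through by the Claisen closure.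

Enone 8 is cut at its C=C bond into aldehyde 4 and α-prenyl β-ketophosphonate 7, itself the alkylation product of phosphonate 5 and prenyl bromide 6. A base-mediated aldol condensation would be shorter but puts the arylidene group on the methyl side of the ketone; an acid-mediated one would go to the right side but would not spare the acetal and the prenyl group. The phosphonate fixes the site of condensation. Forward, a hindered stabilised anion must add to a heteroaromatic aldehyde; the alkene geometry is of no consequence.

Aldehyde 4 is cut at the formyl–C2 bond to 6-(methoxymethoxy)-1-benzofuran 2, the acetal of commercial 1-benzofuran-6-ol 1. C2 is the most acidic position of a benzofuran, so deprotonation and formylation should be regioselective, and the complete benzofuran is bought, not built.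

## Roads not taken

Alternative 1: The furan ring would be made last, by cutting the C2=C3 bond of the benzofuran. In phosphonium salt A2 the ring B carboxylic acid is esterified to a 2-(phosphoniomethyl)phenol; on deprotonation the ylide carbon adds to its own ester carbonyl and the oxaphosphetane collapses to bis-silyl ether A1, from which fluoride frees the target. The acid half of A2 would come from a 1,3,5-trioxygenated benzene ring in which one oxygen is exchanged for the carboxyl carbon (aryl sulfonate, then carbonylation).
- Merits: the two halves are joined by a simple esterification and the crowded C2–C1' bond forms intramolecularly. No alkoxide step intervenes, so silyl ethers can be used and the end-game is fluoride, which is kinder to prenyl and chromene than the acid of step 11. On this point the alternative is better.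
- Weak points: the ester carbonyl of A2 lies between the prenyl group and the chromene vinyl carbon, so ylide addition competes with acyl transfer and ester cleavage. The ring B acid must also carry prenyl, pyran and carboxyl carbon in the right order on a ring whose three oxygens begin alike. C-prenylation, chromene annulation and the exchange of one particular oxygen for carbon are three successive selectivity problems, so the regiochemical difficulty is moved, not removed.
- Comparison: against the milder deprotection, the chosen plan sets a ring B whose pattern follows from the way the ring is made, and a benzofuran that is bought complete.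

Alternative 2: Ring B would be closed by aldol condensation of an open polycarbonyl chain. Heating dioxinone A3 in methanol opens the dioxinone to methyl triketo ester A4. Cs2CO3 then lets the carbon between ester and ketone (C2') attack the benzofuranyl ketone (C1'), and loss of water gives resorcylate A5, which is identical with 14.
- Merits: the sequence is redox-neutral and the ring arrives aromatic, so the dehydrogenation of step 6, the least secure operation of the chosen plan after its key step, is not needed. From A5 on the two routes coincide. In that respect the alternative is better.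
- Weak points: A3 is harder to make than 8. It needs C-acylation of a dioxinone dienolate and a prenyl group on a carbon flanked by two ketones, where O-alkylation and dialkylation compete. A4 can also fold in more than one way: Claisen closure from the prenyl-bearing carbon onto the ester, and lactonisation of an enol oxygen onto the ester, are six-membered closures that compete with the aldol. The wanted electrophile is the least reactive carbonyl of the chain, an aryl ketone conjugated to an electron-rich benzofuran and branched at its α-carbon.
- Comparison: the chosen plan pays one oxidation step for a ring closure with only one possible course and a precursor made in three steps.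

Alternative 3: Both carbon substituents of ring B would be delivered from its oxygens. In bis-ether A6 the two ring B oxygens carry a 1,1-dimethylallyl and a 1,1-dimethylpropargyl group and C4' carries bromine. On heating, the allyl ether should shift to C6' as a prenyl group and the propargyl ether to C2', where hydrogen shift and oxa-6π closure build the pyran, giving bromochromenol A7. Removal of bromine and of the silyl group would finish the synthesis.
- Merits: ring B starts as a symmetrical 5-aryl-1,3-dioxygenated ring available by one cross-coupling, both groups arrive in one thermal operation, ortho delivery is dictated by mechanism, and the sequence is shorter on paper than the chosen one.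
- Weak points: two different tertiary ethers must be put on two equivalent hydroxyls, a statistical desymmetrisation with alkylating agents that prefer elimination. Bromine serves only to block C4' and must later be removed reductively beside a prenyl group, a chromene and a free phenol. Both shifts must end ortho to the benzofuranyl group at temperatures at which a fresh ortho-prenylphenol can cyclise or rearrange further.
- Comparison: the alternative is shorter and more convergent. The chosen plan sets against this that no step depends on telling two equal positions apart, and that nothing is put on only to be taken off except the two acetals.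

Key step: step 5

Remark: conjugate bases formed by simple deprotonation of O–H or enolisable C–H groups are treated as forms of the compound concerned and are not numbered; covalent intermediates that react on in the same flask are numbered.
Remark: compounds 1, 5, 6, 9 and 18 are taken as commercial; 22 is achiral, and the stereocentres of 7, 10–13 and 19 are racemic and transient.

## Route

Step 1
Reactants: 1 1-benzofuran-6-ol
Product: 2 6-(methoxymethoxy)-1-benzofuran
Conditions: MOMCl, iPr2NEt, CH2Cl2, 0 °C to rt
Reagents that add atoms: chloromethyl methyl ether (MOMCl), COCCl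
Why: O-Alkylation of the phenol with the reactive chloromethyl ether under amine base (acetal protection); the methoxymethyl ether is chosen because it survives the aryllithium, methoxide, amide-base and hydride steps and leaves under mild acid.

Step 2
Reactants: 2 6-(methoxymethoxy)-1-benzofuran
Product: 4 6-(methoxymethoxy)-1-benzofuran-2-carbaldehyde, via 2-lithio derivative 3 (not isolated)
Conditions: n-BuLi (1.1 equiv), THF, −78 °C; DMF, −78 to 0 °C; H2O
Reagents that add atoms: N,N-dimethylformamide (DMF), CN(C)C=O
Why: Deprotonation of the most acidic ring position, C2 next to the furan oxygen, and formylation of the aryllithium with DMF; at −78 °C lithiation at C2 should outpace ortho-lithiation beside the acetal.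

Step 3
Reactants: 5 dimethyl (2-oxopropyl)phosphonate; 6 1-bromo-3-methylbut-2-ene
Product: 7 dimethyl (6-methyl-2-oxohept-5-en-3-yl)phosphonate (racemic)
Conditions: NaH, THF, 0 °C; 6, 0 °C to rt
Reagents that add atoms: none
Why: C-Alkylation (SN2) of the sodium enolate of a β-ketophosphonate with an allylic bromide; a slight excess of 5 limits dialkylation, and the new stereocentre is destroyed in step 4.

Step 4
Reactants: 4 6-(methoxymethoxy)-1-benzofuran-2-carbaldehyde; 7 dimethyl (6-methyl-2-oxohept-5-en-3-yl)phosphonate
Product: 8 (3E)-3-{[6-(methoxymethoxy)-1-benzofuran-2-yl]methylidene}-6-methylhept-5-en-2-one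
Conditions: NaH, THF, 0 °C; 4, 0 to 65 °C
Reagents that add atoms: none
Why: Horner–Wadsworth–Emmons olefination of an α-substituted β-ketophosphonate with an aromatic aldehyde, which fixes the prenyl group on the α-carbon of the enone. The E isomer (aryl trans to acetyl) is expected, but either isomer serves in step 5.

Step 5
Reactants: 8 (3E)-3-{[6-(methoxymethoxy)-1-benzofuran-2-yl]methylidene}-6-methylhept-5-en-2-one; 9 dimethyl malonate
Product: 11 methyl 2-[6-(methoxymethoxy)-1-benzofuran-2-yl]-3-(3-methylbut-2-en-1-yl)-4,6-dioxocyclohexane-1-carboxylate (racemic 1,2-trans-2,3-trans isomer), via Michael adduct 10 (not isolated)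
Conditions: NaOMe (1.3 equiv), MeOH, reflux; then 1 M HCl, 0 °C
Reagents that add atoms: none
Why: Methoxide generates the malonate anion, which adds as a stabilised, soft nucleophile to the β-carbon of 8 (the carbon bearing the benzofuran) and so forms the C1'–C2' bond; proton transfer gives adduct 10. The enolate of the acetyl methyl group of 10 then attacks one of the two equivalent ester carbonyls in a Dieckmann-type Claisen condensation, a 6-(enolendo)-exo-trig closure that forms the C3'–C4' bond and ring B and expels methoxide. The only other enolisable position of the ketone, the prenyl-bearing α-carbon, could close nothing larger than a four-membered ring, so ring size secures the regiochemistry of closure. Addition and closure are both reversible, but the 1,3-dione is deprotonated at once to a stabilised enolate, and this sink draws the conjugate addition to the trisubstituted enone forward; reversibility also corrects any 1,2-addition. Three stereocentres arise; the two flanking the aryl-bearing carbon are epimerisable and should settle under thermodynamic control in the all-equatorial 1,2-trans-2,3-trans arrangement, but all isomers lead to the same aromatic ring in step 6. Anhydrous methoxide in methanol and cold acidification keep the remaining ester, which later becomes the pyran carbon, from hydrolysis and decarboxylation. The closest known reaction type is the malonate–enone Michael–Claisen annulation that gives 4-alkoxycarbonyl-5-substituted cyclohexane-1,3-diones on the way to 5-substituted resorcinols.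

Step 6
Reactants: 11 methyl 2-[6-(methoxymethoxy)-1-benzofuran-2-yl]-3-(3-methylbut-2-en-1-yl)-4,6-dioxocyclohexane-1-carboxylate
Product: 14 methyl 2,4-dihydroxy-6-[6-(methoxymethoxy)-1-benzofuran-2-yl]-5-(3-methylbut-2-en-1-yl)benzoate, via selenide 12 (not isolated), via selenoxide 13 (not isolated)
Conditions: LiN(iPr)2 (2.2 equiv), THF, −78 °C; PhSeBr (1.05 equiv), −78 °C; AcOH; 30% H2O2, 0 °C to rt
Reagents that add atoms: none
Why: Two equivalents of amide base give the dianion, whose ester-stabilised carbon (the future C2') is the most nucleophilic site and should be selenenylated anti to the neighbouring benzofuranyl group, placing selenium syn to the hydrogen on the aryl-bearing carbon. Oxidation to selenoxide 13 and syn-elimination at or below room temperature (α-selenenylation/selenoxide elimination of a β-keto ester) give the keto tautomer of 14, which enolises at once to the aromatic ring. No halogen, quinone or strong acid is present, and the buffered amine limits addition of selenium by-products to the prenyl group.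

Step 7
Reactants: 14 methyl 2,4-dihydroxy-6-[6-(methoxymethoxy)-1-benzofuran-2-yl]-5-(3-methylbut-2-en-1-yl)benzoate
Product: 15 methyl 2-hydroxy-4-(methoxymethoxy)-6-[6-(methoxymethoxy)-1-benzofuran-2-yl]-5-(3-methylbut-2-en-1-yl)benzoate
Conditions: MOMCl (1.1 equiv), iPr2NEt, CH2Cl2, 0 °C
Reagents that add atoms: chloromethyl methyl ether (MOMCl), COCCl
Why: The hydroxyl para to the ester is free whereas the ortho hydroxyl is held in a hydrogen bond to the ester carbonyl, so one equivalent of reagent should alkylate the former selectively, as in other 2,4-dihydroxybenzoates. Masking the para oxygen makes the ester reducible and keeps the derived benzylic alcohol from quinone methide chemistry.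

Step 8
Reactants: 15 methyl 2-hydroxy-4-(methoxymethoxy)-6-[6-(methoxymethoxy)-1-benzofuran-2-yl]-5-(3-methylbut-2-en-1-yl)benzoate
Product: 16 2-(hydroxymethyl)-5-(methoxymethoxy)-3-[6-(methoxymethoxy)-1-benzofuran-2-yl]-4-(3-methylbut-2-en-1-yl)phenol
Conditions: LiAlH4, THF, 0 °C to rt; aq. KNaC4H4O6 (potassium sodium tartrate) work-up
Reagents that add atoms: none
Why: Hydride reduction of a salicylate ester to the benzylic alcohol; aluminium bound to the ortho phenoxide delivers hydride to the hindered carbonyl, and the low temperature avoids hydrogenolysis of the benzylic C–O bond.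

Step 9
Reactants: 16 2-(hydroxymethyl)-5-(methoxymethoxy)-3-[6-(methoxymethoxy)-1-benzofuran-2-yl]-4-(3-methylbut-2-en-1-yl)phenol
Product: 17 2-hydroxy-4-(methoxymethoxy)-6-[6-(methoxymethoxy)-1-benzofuran-2-yl]-5-(3-methylbut-2-en-1-yl)benzaldehyde
Conditions: MnO2 (activated, excess), CH2Cl2, rt
Reagents that add atoms: none
Why: Selective heterogeneous oxidation of an activated benzylic alcohol by MnO2; the phenol, prenyl group, benzofuran and acetals are inert, and the hydrogen-bonded salicylaldehyde is not oxidised further.

Step 10
Reactants: 17 2-hydroxy-4-(methoxymethoxy)-6-[6-(methoxymethoxy)-1-benzofuran-2-yl]-5-(3-methylbut-2-en-1-yl)benzaldehyde; 18 (2-methylprop-1-en-1-yl)boronic acid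
Product: 21 7-(methoxymethoxy)-5-[6-(methoxymethoxy)-1-benzofuran-2-yl]-2,2-dimethyl-6-(3-methylbut-2-en-1-yl)-2H-chromene, via aminophenol 19 (not isolated), via quinone methide 20 (not isolated)
Conditions: Bn2NH (40 mol %), 1,4-dioxane, 90 °C
Reagents that add atoms: none
Why: Amine-catalysed Petasis-type chromene synthesis: the amine and the aldehyde form an iminium ion, the boronic acid is bound by the ortho phenoxide and transfers its alkenyl group to carbon (19), and at 90 °C the amine is expelled to give ortho-quinone methide 20, whose oxa-6π electrocyclisation closes the pyran. The aldehyde carbon, which stems from the malonate ester, becomes C4 of the chromene, and only the hydroxyl ortho to it can close, so no isomeric pyran can form.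

Step 11
Reactants: 21 7-(methoxymethoxy)-5-[6-(methoxymethoxy)-1-benzofuran-2-yl]-2,2-dimethyl-6-(3-methylbut-2-en-1-yl)-2H-chromene
Product: 22 cathafuran C, 5-(6-hydroxy-1-benzofuran-2-yl)-2,2-dimethyl-6-(3-methylbut-2-en-1-yl)-2H-chromen-7-ol
Conditions: conc. HCl (cat.), MeOH, rt to 40 °C
Reagents that add atoms: none
Why: Acid-catalysed transacetalisation of both aryl methoxymethyl ethers to the solvent (acetal solvolysis); dilute acid near room temperature, as used for other ortho-prenylphenols, is chosen so that neither the prenyl group nor the chromene double bond is protonated.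

## Compound list

1 | 1-benzofuran-6-ol | Oc1ccc2ccoc2c1 | starting material
2 | 6-(methoxymethoxy)-1-benzofuran | COCOc1ccc2ccoc2c1 | intermediate
3 | [6-(methoxymethoxy)-1-benzofuran-2-yl]lithium | COCOc1ccc2cc([Li])oc2c1 | intermediate (not isolated)
4 | 6-(methoxymethoxy)-1-benzofuran-2-carbaldehyde | COCOc1ccc2cc(C=O)oc2c1 | intermediate
5 | dimethyl (2-oxopropyl)phosphonate | COP(=O)(CC(C)=O)OC | starting material
6 | 1-bromo-3-methylbut-2-ene | CC(C)=CCBr | starting material
7 | dimethyl (6-methyl-2-oxohept-5-en-3-yl)phosphonate (racemic) | COP(=O)(OC)C(CC=C(C)C)C(C)=O | intermediate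
8 | (3E)-3-{[6-(methoxymethoxy)-1-benzofuran-2-yl]methylidene}-6-methylhept-5-en-2-one | CC(=O)/C(CC=C(C)C)=C/c1cc2ccc(OCOC)cc2o1 | intermediate
9 | dimethyl malonate | COC(=O)CC(=O)OC | starting material
10 | dimethyl 2-{2-acetyl-1-[6-(methoxymethoxy)-1-benzofuran-2-yl]-5-methylhex-4-en-1-yl}propanedioate (mixture of diastereomers) | COC(=O)C(C(=O)OC)C(c1cc2ccc(OCOC)cc2o1)C(CC=C(C)C)C(C)=O | intermediate (not isolated)
11 | methyl 2-[6-(methoxymethoxy)-1-benzofuran-2-yl]-3-(3-methylbut-2-en-1-yl)-4,6-dioxocyclohexane-1-carboxylate (racemic, 1,2-trans-2,3-trans isomer drawn; largely enolised) | COC(=O)[C@@H]1C(=O)CC(=O)[C@H](CC=C(C)C)[C@H]1c1cc2ccc(OCOC)cc2o1 | intermediate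
12 | methyl 2-[6-(methoxymethoxy)-1-benzofuran-2-yl]-3-(3-methylbut-2-en-1-yl)-4,6-dioxo-1-(phenylselanyl)cyclohexane-1-carboxylate (racemic; selanyl group trans to the benzofuranyl group, as expected) | COC(=O)[C@@]1([Se]c2ccccc2)C(=O)CC(=O)[C@H](CC=C(C)C)[C@H]1c1cc2ccc(OCOC)cc2o1 | intermediate (not isolated)
13 | methyl 1-(benzeneseleninyl)-2-[6-(methoxymethoxy)-1-benzofuran-2-yl]-3-(3-methylbut-2-en-1-yl)-4,6-dioxocyclohexane-1-carboxylate (racemic; both configurations at selenium) | COC(=O)[C@@]1([Se](=O)c2ccccc2)C(=O)CC(=O)[C@H](CC=C(C)C)[C@H]1c1cc2ccc(OCOC)cc2o1 | intermediate (not isolated)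
14 | methyl 2,4-dihydroxy-6-[6-(methoxymethoxy)-1-benzofuran-2-yl]-5-(3-methylbut-2-en-1-yl)benzoate | COC(=O)c1c(O)cc(O)c(CC=C(C)C)c1-c1cc2ccc(OCOC)cc2o1 | intermediate
15 | methyl 2-hydroxy-4-(methoxymethoxy)-6-[6-(methoxymethoxy)-1-benzofuran-2-yl]-5-(3-methylbut-2-en-1-yl)benzoate | COC(=O)c1c(O)cc(OCOC)c(CC=C(C)C)c1-c1cc2ccc(OCOC)cc2o1 | intermediate
16 | 2-(hydroxymethyl)-5-(methoxymethoxy)-3-[6-(methoxymethoxy)-1-benzofuran-2-yl]-4-(3-methylbut-2-en-1-yl)phenol | OCc1c(O)cc(OCOC)c(CC=C(C)C)c1-c1cc2ccc(OCOC)cc2o1 | intermediate
17 | 2-hydroxy-4-(methoxymethoxy)-6-[6-(methoxymethoxy)-1-benzofuran-2-yl]-5-(3-methylbut-2-en-1-yl)benzaldehyde | O=Cc1c(O)cc(OCOC)c(CC=C(C)C)c1-c1cc2ccc(OCOC)cc2o1 | intermediate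
18 | (2-methylprop-1-en-1-yl)boronic acid | CC(C)=CB(O)O | starting material
19 | 2-[1-(dibenzylamino)-3-methylbut-2-en-1-yl]-5-(methoxymethoxy)-3-[6-(methoxymethoxy)-1-benzofuran-2-yl]-4-(3-methylbut-2-en-1-yl)phenol (racemic) | CC(C)=CC(N(Cc1ccccc1)Cc1ccccc1)c1c(O)cc(OCOC)c(CC=C(C)C)c1-c1cc2ccc(OCOC)cc2o1 | intermediate (not isolated)
20 | (6Z)-3-(methoxymethoxy)-5-[6-(methoxymethoxy)-1-benzofuran-2-yl]-6-(3-methylbut-2-en-1-ylidene)-4-(3-methylbut-2-en-1-yl)cyclohexa-2,4-dien-1-one | CC(C)=C/C=C1\C(=O)C=C(OCOC)C(CC=C(C)C)=C1c1cc2ccc(OCOC)cc2o1 | intermediate (not isolated)
21 | 7-(methoxymethoxy)-5-[6-(methoxymethoxy)-1-benzofuran-2-yl]-2,2-dimethyl-6-(3-methylbut-2-en-1-yl)-2H-chromene | CC(C)=CCc1c(OCOC)cc2c(c1-c1cc3ccc(OCOC)cc3o1)C=CC(C)(C)O2 | intermediate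
22 | cathafuran C, 5-(6-hydroxy-1-benzofuran-2-yl)-2,2-dimethyl-6-(3-methylbut-2-en-1-yl)-2H-chromen-7-ol (achiral) | CC(C)=CCc1c(O)cc2c(c1-c1cc3ccc(O)cc3o1)C=CC(C)(C)O2 | target

## Step count and uncertain steps

Total step count: 11. Longest linear sequence: 10 steps (from 1 through steps 1, 2 and 4–11); step 3 is a one-step side branch.

Step 5 (key step). The conjugate addition may stall or revert. The β-carbon of 8 is trisubstituted and conjugated to an electron-rich benzofuran, so little adduct 10 may be present at equilibrium, and the ring closure that must pull it through then competes with methoxide-induced self-condensation through the acetyl enolate. The fallback forms the other pair of ring bonds (C1'–C6' and C4'–C5') and makes the same product. It sets out from 4: Knoevenagel condensation with methyl acetoacetate (piperidine, AcOH) should give methyl 2-acetyl-3-[6-(methoxymethoxy)-1-benzofuran-2-yl]prop-2-enoate F1, a doubly activated acceptor. The lithium enolate of methyl 5-methylhex-4-enoate F2 (from 2-methylbut-3-en-2-ol and trimethyl orthoacetate by Johnson–Claisen rearrangement) is added to it at −78 °C to give dimethyl 2-acetyl-3-[6-(methoxymethoxy)-1-benzofuran-2-yl]-4-(3-methylbut-2-en-1-yl)pentanedioate F3. NaOMe in MeOH then closes the ring by Dieckmann-type attack of the acetyl methyl group on the hexenoate ester, and the sequence returns to the route at 11. It is second choice because it needs a kinetic ester enolate in place of a malonate.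

Step 6. Three processes threaten: selenenylation at the carbon between the two ketones if the dianion is not fully formed, addition of electrophilic selenium or peroxide-derived species to the prenyl double bond, and entry of selenium cis to the benzofuran, which would leave no syn hydrogen. The fallback sets out from 11 and uses no oxidant: the same dianion is treated at −78 °C with N-tert-butylbenzenesulfinimidoyl chloride. The adduct methyl 1-(N-tert-butyl-S-phenylsulfinimidoyl)-2-[6-(methoxymethoxy)-1-benzofuran-2-yl]-3-(3-methylbut-2-en-1-yl)-4,6-dioxocyclohexane-1-carboxylate F4 should eliminate in the cold by a syn pathway, and tautomerisation returns the sequence to the route at 14.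

Step 10. Iminium formation may be slow at an aldehyde that lies between a hydroxyl and a benzofuranyl group and is deactivated by a para alkoxy group. Protodeboronation of 18 at 90 °C and incomplete loss of amine from 19 are further risks. The fallback sets out from 17: addition of (2-methylprop-1-en-1-yl)magnesium bromide (3 equiv, THF, 0 °C) gives 2-(1-hydroxy-3-methylbut-2-en-1-yl)-5-(methoxymethoxy)-3-[6-(methoxymethoxy)-1-benzofuran-2-yl]-4-(3-methylbut-2-en-1-yl)phenol F5. Heating F5 in toluene, if needed with a trace of pyridinium p-toluenesulfonate, dehydrates it through quinone methide 20, and the sequence returns to the route at 21.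

Step 11. Acid may add the freshly freed C7 hydroxyl to the prenyl double bond (chroman closure) or protonate the chromene double bond with addition of methanol; cleavage of the more hindered acetal may also be incomplete. The fallback changes the order of events and sets out from 17.
- Both acetals are cleaved first (HCl, MeOH), while no chromene is present and the formyl group lowers the electron density of ring B, to give 2,4-dihydroxy-6-(6-hydroxy-1-benzofuran-2-yl)-5-(3-methylbut-2-en-1-yl)benzaldehyde F6.
- The chromene is then closed on the free triphenol with 18 and Bn2NH as in step 10. This runs through 4-[1-(dibenzylamino)-3-methylbut-2-en-1-yl]-5-(6-hydroxy-1-benzofuran-2-yl)-6-(3-methylbut-2-en-1-yl)benzene-1,3-diol F7 and (6Z)-3-hydroxy-5-(6-hydroxy-1-benzofuran-2-yl)-6-(3-methylbut-2-en-1-ylidene)-4-(3-methylbut-2-en-1-yl)cyclohexa-2,4-dien-1-one F8, and returns to the route at 22.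

Step 4. Addition of the hindered, α-branched phosphonate anion to 4 may be sluggish and reversible, with base-induced decomposition of the aldehyde as the competing process. The fallback sets out from 4: Morita–Baylis–Hillman reaction with but-3-en-2-one (DABCO) gives 3-{hydroxy[6-(methoxymethoxy)-1-benzofuran-2-yl]methyl}but-3-en-2-one F9. Acetylation (Ac2O, pyridine, DMAP) gives 1-[6-(methoxymethoxy)-1-benzofuran-2-yl]-2-methylidene-3-oxobutyl acetate F10. SN2' displacement of acetate by (2-methylprop-1-en-1-yl)magnesium bromide with catalytic CuI at −78 °C then installs the prenyl group on the α-carbon, and the sequence returns to the route at 8.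

## Further compounds

F1 | step 5 | methyl 2-acetyl-3-[6-(methoxymethoxy)-1-benzofuran-2-yl]prop-2-enoate (E/Z mixture) | COC(=O)C(C(C)=O)=Cc1cc2ccc(OCOC)cc2o1
F2 | step 5 | methyl 5-methylhex-4-enoate | COC(=O)CCC=C(C)C
F3 | step 5 | dimethyl 2-acetyl-3-[6-(methoxymethoxy)-1-benzofuran-2-yl]-4-(3-methylbut-2-en-1-yl)pentanedioate (mixture of diastereomers) | COC(=O)C(C(C)=O)C(c1cc2ccc(OCOC)cc2o1)C(CC=C(C)C)C(=O)OC
F4 | step 6 | methyl 1-(N-tert-butyl-S-phenylsulfinimidoyl)-2-[6-(methoxymethoxy)-1-benzofuran-2-yl]-3-(3-methylbut-2-en-1-yl)-4,6-dioxocyclohexane-1-carboxylate (racemic; sulfur trans to the benzofuranyl group) | COC(=O)[C@@]1(S(=NC(C)(C)C)c2ccccc2)C(=O)CC(=O)[C@H](CC=C(C)C)[C@H]1c1cc2ccc(OCOC)cc2o1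
F5 | step 10 | 2-(1-hydroxy-3-methylbut-2-en-1-yl)-5-(methoxymethoxy)-3-[6-(methoxymethoxy)-1-benzofuran-2-yl]-4-(3-methylbut-2-en-1-yl)phenol (racemic) | CC(C)=CC(O)c1c(O)cc(OCOC)c(CC=C(C)C)c1-c1cc2ccc(OCOC)cc2o1
F6 | step 11 | 2,4-dihydroxy-6-(6-hydroxy-1-benzofuran-2-yl)-5-(3-methylbut-2-en-1-yl)benzaldehyde | O=Cc1c(O)cc(O)c(CC=C(C)C)c1-c1cc2ccc(O)cc2o1
F7 | step 11 | 4-[1-(dibenzylamino)-3-methylbut-2-en-1-yl]-5-(6-hydroxy-1-benzofuran-2-yl)-6-(3-methylbut-2-en-1-yl)benzene-1,3-diol (racemic) | CC(C)=CC(N(Cc1ccccc1)Cc1ccccc1)c1c(O)cc(O)c(CC=C(C)C)c1-c1cc2ccc(O)cc2o1
F8 | step 11 | (6Z)-3-hydroxy-5-(6-hydroxy-1-benzofuran-2-yl)-6-(3-methylbut-2-en-1-ylidene)-4-(3-methylbut-2-en-1-yl)cyclohexa-2,4-dien-1-one | CC(C)=C/C=C1\C(=O)C=C(O)C(CC=C(C)C)=C1c1cc2ccc(O)cc2o1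
F9 | step 4 | 3-{hydroxy[6-(methoxymethoxy)-1-benzofuran-2-yl]methyl}but-3-en-2-one (racemic) | CC(=O)C(=C)C(O)c1cc2ccc(OCOC)cc2o1
F10 | step 4 | 1-[6-(methoxymethoxy)-1-benzofuran-2-yl]-2-methylidene-3-oxobutyl acetate (racemic) | CC(=O)OC(C(=C)C(C)=O)c1cc2ccc(OCOC)cc2o1
A1 | alternative 1 | 2-{2,2-dimethyl-6-(3-methylbut-2-en-1-yl)-7-[tri(propan-2-yl)silyloxy]-2H-chromen-5-yl}-6-[tri(propan-2-yl)silyloxy]-1-benzofuran | CC(C)=CCc1c(O[Si](C(C)C)(C(C)C)C(C)C)cc2OC(C)(C)C=Cc2c1-c1cc2ccc(O[Si](C(C)C)(C(C)C)C(C)C)cc2o1
A2 | alternative 1 | {2-[({2,2-dimethyl-6-(3-methylbut-2-en-1-yl)-7-[tri(propan-2-yl)silyloxy]-2H-chromen-5-yl}carbonyl)oxy]-4-[tri(propan-2-yl)silyloxy]benzyl}(triphenyl)phosphonium bromide | CC(C)=CCc1c(O[Si](C(C)C)(C(C)C)C(C)C)cc2OC(C)(C)C=Cc2c1C(=O)Oc1cc(O[Si](C(C)C)(C(C)C)C(C)C)ccc1C[P+](c1ccccc1)(c1ccccc1)c1ccccc1.[Br-]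
A3 | alternative 2 | 6-{4-[6-(methoxymethoxy)-1-benzofuran-2-yl]-3-(3-methylbut-2-en-1-yl)-2,4-dioxobutyl}-2,2-dimethyl-4H-1,3-dioxin-4-one (racemic) | CC1(C)OC(=O)C=C(CC(=O)C(CC=C(C)C)C(=O)c2cc3ccc(OCOC)cc3o2)O1
A4 | alternative 2 | methyl 7-[6-(methoxymethoxy)-1-benzofuran-2-yl]-6-(3-methylbut-2-en-1-yl)-3,5,7-trioxoheptanoate (racemic) | COC(=O)CC(=O)CC(=O)C(CC=C(C)C)C(=O)c1cc2ccc(OCOC)cc2o1
A5 | alternative 2 | methyl 2,4-dihydroxy-6-[6-(methoxymethoxy)-1-benzofuran-2-yl]-5-(3-methylbut-2-en-1-yl)benzoate (identical with 14) | COC(=O)c1c(O)cc(O)c(CC=C(C)C)c1-c1cc2ccc(OCOC)cc2o1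
A6 | alternative 3 | 2-{4-bromo-3-[(2-methylbut-3-en-2-yl)oxy]-5-[(2-methylbut-3-yn-2-yl)oxy]phenyl}-6-[tri(propan-2-yl)silyloxy]-1-benzofuran | C=CC(C)(C)Oc1cc(-c2cc3ccc(O[Si](C(C)C)(C(C)C)C(C)C)cc3o2)cc(OC(C)(C)C#C)c1Br
A7 | alternative 3 | 8-bromo-2,2-dimethyl-6-(3-methylbut-2-en-1-yl)-5-{6-[tri(propan-2-yl)silyloxy]-1-benzofuran-2-yl}-2H-chromen-7-ol | CC(C)=CCc1c(O)c(Br)c2OC(C)(C)C=Cc2c1-c1cc2ccc(O[Si](C(C)C)(C(C)C)C(C)C)cc2o1
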